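## The problem

Compound 14 is an unsymmetrical dialkyl ether in which one oxygen links the secondary allylic carbon of a 3-methylbut-3-en-2-yl unit to the gem-dimethyl carbon of a 2-hydroxy-3-methylbutyl unit, and each C5 unit ends in a CH2 group bonded to C8 of a 7-methoxycoumarin. Since the coumarin ring system can be bought, no ring has to be made, and the work lies in a ten-carbon chain that holds one crowded secondary–tertiary ether and two aryl–CH2 bonds. The two stereocentres, the ether-bearing carbon of the butenyl half and the carbinol carbon of the hydroxybutyl half, are both (S) and are separated by the O–C(CH3)2 link, so neither can control the other and each has to be set by a reagent. The lactones are opened by hydroxide, alkoxide, hydride and polar organometallics and their C3=C4 bonds accept nucleophiles and radicals; the tertiary, allylic ether ionises under strong acid; and the isopropenyl group rules out hydrogenation and strong electrophiles. Both CH2 carbons carry a β-oxygen, so a carbanion or a polar carbon–metal bond there would expel that oxygen, and C8 of each coumarin lies between the C7 methoxy group and the ring oxygen O1, so every bond made there is made at a doubly ortho-substituted carbon. The feature that opens the chosen route is that both arenes are held by the same kind of bond, C8(sp2)–CH2(sp3), to a primary carbon one atom away from a stereocentre. The whole C10 ether with both stereocentres can therefore be finished before any arene is present, and the two coumarins can be added last, one at a CH2–I carbon and one at an oxirane CH2 carbon.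

## Retrosynthesis

**14 to 8 and two molecules of 11.** Both C8–CH2 bonds are cut. The neighbouring cuts are worse: cutting CH2–CH would put the formation of a stereocentre into the coupling, and cutting the ether late would require a hindered etherification in the presence of two lactones. The chosen cut removes twenty of the thirty carbons as a ready-made ring system and leaves the arene-free iodo epoxide 8 and 8-iodo-7-methoxycoumarin 11. The forward reaction must form two sp2–sp3 bonds at a crowded aryl carbon without a base or nucleophile that opens lactones and without a carbanion β to oxygen. A nickel-catalysed reductive coupling of two electrophiles, which runs through alkyl radicals, meets both conditions.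

**11 to 10 to umbelliferone 9.** The O–CH3 and C8–I bonds are cut. Iodinating the phenoxide of 9 places iodine at C8, between the two oxygens, which is the position the free phenol activates most. Methylating first would give up this selectivity, so iodination comes first and methylation second.

**8 to 7 to 6.** The oxirane C–O bond and both C–I bonds are cut, leading back to triol 6. The two primary hydroxyls of 6 are of the same kind and can be converted to iodides in one operation, while the secondary hydroxyl is shielded by the neighbouring quaternary carbon and is left alone. The oxirane is closed from the resulting iodohydrin 7. Compound 8, not 7, is the coupling partner: the oxirane releases its iodohydrin only as fast as iodide is turned over, so a vicinal iodohydrin is never held at full concentration over manganese and low-valent nickel, where reductive loss of the oxygen would threaten.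

**6 to 5 to 3 and 4.** After adding back two silyl groups, the ether C–O bond at the tertiary carbon is cut. This side is chosen because a Lewis-acid-activated trisubstituted oxirane accepts an alcohol at its tertiary carbon. The other side would need a tertiary alkoxide to displace at a secondary allylic carbon, or an allyl cation that scrambles position and configuration. The oxirane oxygen of 3 stays on C2 and becomes the secondary hydroxyl of the target, so that group needs no step of its own. The precursors are two C5 pieces, epoxide 3 and allylic alcohol 4, and their union is a plain addition in which no atom is lost. The forward reaction must favour attack at C3 by a hindered alcohol over hydride shift, fluoride transfer and proton loss.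

**4 to 3.** Compound 4 is an isomer of 3: opening the C3–O bond with loss of a methyl proton gives the isopropenyl carbinol. The C2–O bond is not touched, so the (2S) centre of 3 becomes the (2R) centre of 4 with the same spatial arrangement; only the priority order changes. One chiral building block therefore supplies both halves.

**3 to 2 to prenol 1.** The O–Si bond and the oxirane are cut. A single Sharpless asymmetric epoxidation sets the only stereocentre that the route creates by a reagent, and it is used twice. Because both halves come from the same batch, the minor enantiomer of 3 should end up mainly in diastereomers of 5, which chromatography can remove (statistical amplification of enantiomeric purity). The tert-butyldiphenylsilyl group is chosen because it survives Et2Al(TMP) and BF3, makes the small fragments non-volatile and UV-visible, and is removed from both ends at once.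

## Roads not taken

Alternative 1: lactone tether. The cut is the bond from the ether oxygen to the secondary carbon of the butenyl half, made inside a ring. In the hydroxy ester A2 the two coumarin-bearing halves are held together by an ester; its α-hydroxyl is triflated and the tertiary hydroxyl displaces the triflate with inversion, closing the dioxanone A1. The merit is that the hindered ether is formed intramolecularly through a six-membered transition state with defined inversion. In this respect the road is better than the chosen plan, whose step 3 makes the same ether between two molecules under acid catalysis. The weak points lie after the ring closure. The ring carbonyl of A1 must still become the isopropenyl group, which needs methyl addition and methylenation at one ester in the presence of two coumarin lactones of similar reactivity. The triflate stage has β-hydrogens on a benzylic-type CH2 and can undergo elimination, and its α-centre can epimerise. Each coumarin-bearing half also needs its own asymmetric synthesis. The chosen plan accepts a less certain ether formation on cheap, arene-free material; in return it uses one asymmetric step for both centres and has no transformation after the coumarins arrive.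

Alternative 2: both pyranone rings closed last. The cuts are O1–C2 and C3=C4 of each coumarin. The bis-salicylaldehyde A4 reacts twice with (triphenylphosphoranylidene)ketene A5: each phenol adds to the ketene and the resulting ylide condenses with the neighbouring aldehyde. The product is the triethylsilyl ether A3, which is desilylated to 14. The merit is that the annulation is neutral and mild and runs in two directions at once, and that the aryl–CH2 bonds are made while the arenes carry no lactone and no C3=C4 acceptor. In that respect it is safer than the chosen key step, where alkyl radicals meet a coumarin. The weak points are that the same crowded aryl–CH2 bonds still have to be made, only earlier, on 1,2,3,4-tetrasubstituted arenes whose phenol and aldehyde need protection; that the secondary hydroxyl must be silylated because A5 acylates alcohols; and that protection, two annulations and deprotection follow the carbon–carbon bond formation. The chosen plan buys the finished heterocycle and ends at the coupling, and this brevity is what it has to set against the greater chemical safety of Alternative 2.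

Alternative 3: both benzene rings built by benzannulation. The cuts are C8–C8a and C6–C7 of each ring A. The bis(1-methoxyalkyne) A7 is heated with two equivalents of cyclobutenone A8; each ring-opened molecule of A8 adds to one ynol ether of A7 and the adduct rearranges to an aromatic ring, giving the bis-phenol A6. The merit is that the crowded 1,2,3-substitution pattern comes from the regiochemistry of the annulation, not from a coupling at a hindered carbon. This avoids the weakest point of the chosen plan, nickel insertion into a doubly ortho-substituted C–I bond. The weak points are that the heating exposes the allylic tertiary ether and the isopropenyl group to the ring-opened form of A8, which also adds to alkenes; that A8 is unstable and A7 carries two sensitive ynol ethers that must first be attached at the same two CH2 carbons; and that A6 is still two steps per ring from a coumarin (ortho-formylation and pyranone closure). The chosen plan has a harder single coupling but no endgame, whereas Alternative 3 has an easier ring-forming event and a long, twofold finish.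

Key step: step 9

Remark on the chemistry: L-(+)-diethyl tartrate is taken to give the (2S)-epoxy alcohol from prenol, the same sense of oxygen delivery as in the epoxidation of geraniol to its (2S,3S)-epoxide. If the opposite sense were found, D-(−)-diethyl tartrate would be used.

## Route

Step 1
Reactants: 1 prenol (3-methylbut-2-en-1-ol)
Product: 3 tert-butyl{[(2S)-3,3-dimethyloxiran-2-yl]methoxy}diphenylsilane, via epoxy alcohol 2 (not isolated)
Conditions: Ti(OiPr)4 (5 mol%), L-(+)-diethyl tartrate (6 mol%), tBuOOH, 4 Å molecular sieves, CH2Cl2, −20 °C; then P(OMe)3; then TBDPSCl, Et3N, DMAP (cat.), −20 to 0 °C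
Reagents that add atoms: tert-butyl hydroperoxide CC(C)(C)OO; tert-butyl(chloro)diphenylsilane CC(C)(C)[Si](Cl)(c1ccccc1)c1ccccc1
Why: Sharpless asymmetric epoxidation of a primary allylic alcohol, in which the catalyst formed from Ti(OiPr)4 and the tartrate delivers oxygen to one face and sets the (2S) centre; silylation in the same flask avoids isolating the small, water-soluble epoxy alcohol 2.

Step 2
Reactants: 3 tert-butyl{[(2S)-3,3-dimethyloxiran-2-yl]methoxy}diphenylsilane
Product: 4 (2R)-1-[(tert-butyldiphenylsilyl)oxy]-3-methylbut-3-en-2-ol
Conditions: Et2AlCl, LiTMP (forms Et2Al(TMP)), toluene, 0 °C; aq. potassium sodium tartrate work-up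
Reagents that add atoms: none
Why: Et2Al(TMP)-mediated isomerisation of a trisubstituted oxirane to an allylic alcohol: aluminium binds the oxirane oxygen, the C3–O bond breaks and the amide removes a methyl proton; the C2–O bond is untouched, so the stereocentre is kept and only its descriptor changes.

Step 3
Reactants: 3 tert-butyl{[(2S)-3,3-dimethyloxiran-2-yl]methoxy}diphenylsilane; 4 (2R)-1-[(tert-butyldiphenylsilyl)oxy]-3-methylbut-3-en-2-ol
Product: 5 (2S)-1-[(tert-butyldiphenylsilyl)oxy]-3-({(2R)-1-[(tert-butyldiphenylsilyl)oxy]-3-methylbut-3-en-2-yl}oxy)-3-methylbutan-2-ol
Conditions: BF3·OEt2 (20 mol%), CH2Cl2, −40 to −10 °C; 3 added slowly to a 2.5-fold amount of 4, the unreacted surplus of which is recovered by chromatography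
Reagents that add atoms: none
Why: Lewis-acid-catalysed alcoholysis of a trisubstituted oxirane, which takes the alcohol at the tertiary carbon because that carbon carries the positive charge of the activated oxirane; it is an addition of one molecule of 4 to one molecule of 3, so every atom of both partners is kept in 5. C3 is not stereogenic and the oxirane oxygen stays on C2, so both stereocentres are carried through unchanged.

Step 4
Reactants: 5 (2S)-1-[(tert-butyldiphenylsilyl)oxy]-3-({(2R)-1-[(tert-butyldiphenylsilyl)oxy]-3-methylbut-3-en-2-yl}oxy)-3-methylbutan-2-ol
Product: 6 (2S)-3-{[(2R)-1-hydroxy-3-methylbut-3-en-2-yl]oxy}-3-methylbutane-1,2-diol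
Conditions: NH4F, MeOH, 50 °C
Reagents that add atoms: none
Why: Fluoride cleavage of two primary silyl ethers under near-neutral conditions that leave the allylic tertiary ether alone; the polar triol is isolated without aqueous work-up.

Step 5
Reactants: 6 (2S)-3-{[(2R)-1-hydroxy-3-methylbut-3-en-2-yl]oxy}-3-methylbutane-1,2-diol
Product: 7 (2R)-1-iodo-3-{[(2R)-1-iodo-3-methylbut-3-en-2-yl]oxy}-3-methylbutan-2-ol
Conditions: I2, PPh3, imidazole, THF, 0 °C to rt
Reagents that add atoms: iodine II
Why: Appel iodination converts both primary hydroxyls through alkoxyphosphonium ions displaced by iodide, while the secondary hydroxyl next to the quaternary carbon is too hindered to react; no stereocentre is involved.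

Step 6
Reactants: 7 (2R)-1-iodo-3-{[(2R)-1-iodo-3-methylbut-3-en-2-yl]oxy}-3-methylbutan-2-ol
Product: 8 (2S)-2-(2-{[(2R)-1-iodo-3-methylbut-3-en-2-yl]oxy}propan-2-yl)oxirane
Conditions: K2CO3, MeOH, 0 °C
Reagents that add atoms: none
Why: Intramolecular Williamson closure of a vicinal iodohydrin (3-exo-tet), which should be far faster than attack of the same alkoxide on the distant CH2I; displacement occurs at the primary carbon, so the carbinol centre keeps its configuration.

Step 7
Reactants: 9 umbelliferone (7-hydroxy-2H-chromen-2-one)
Product: 10 7-hydroxy-8-iodo-2H-chromen-2-one
Conditions: I2, KI, aq. NH3, 0 °C to rt; acidic work-up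
Reagents that add atoms: iodine II
Why: Electrophilic aromatic iodination of the phenoxide, directed to C8, the ortho position lying between the two ring-activating oxygens; a single equivalent of iodine limits 6,8-diiodination.

Step 8
Reactants: 10 7-hydroxy-8-iodo-2H-chromen-2-one
Product: 11 8-iodo-7-methoxy-2H-chromen-2-one
Conditions: MeI, K2CO3, acetone, reflux
Reagents that add atoms: iodomethane CI
Why: Williamson O-methylation of an acidic phenol with a weak base that does not open the lactone.

Step 9
Reactants: 8 (2S)-2-(2-{[(2R)-1-iodo-3-methylbut-3-en-2-yl]oxy}propan-2-yl)oxirane; 11 8-iodo-7-methoxy-2H-chromen-2-one (2 equiv)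
Product: 14 8-[(2S)-2-hydroxy-3-{[(2S)-1-(7-methoxy-2-oxo-2H-chromen-8-yl)-3-methylbut-3-en-2-yl]oxy}-3-methylbutyl]-7-methoxy-2H-chromen-2-one, via monoarylated epoxide 12 (not isolated), via monoarylated iodohydrin 13 (not isolated)
Conditions: NiBr2·glyme (20 mol%), 4,4'-di-tert-butyl-2,2'-bipyridine (20 mol%), NaI (0.5 equiv), Et3N·HCl (1.2 equiv), Mn powder (4 equiv), DMPU, 25–40 °C; a third equivalent of 11 is charged to offset biaryl formation
Reagents that add atoms: none
Why: Zerovalent nickel, formed from NiBr2·glyme and Mn, inserts into the C8–I bond of 11 to give an arylnickel iodide of divalent nickel. The primary iodide of 8 gives a primary radical by halogen abstraction at low-valent nickel; the arylnickel captures it and reductive elimination from trivalent nickel forms the first C8–CH2 bond (12). Iodide, with Et3N·HCl as proton source, then opens the oxirane of 12 at its unsubstituted CH2 to give iodohydrin 13, whose C–I bond enters the same cycle and forms the second C8–CH2 bond; the order in which the two arms react does not matter. The closest known reaction type is the nickel/bipyridine-catalysed reductive cross-electrophile coupling of aryl halides with primary alkyl iodides and, under iodide co-catalysis, with terminal epoxides. No ring is closed and no stereocentre is formed; both existing stereocentres sit one carbon from the radical centres and are not touched. The step needs cross-coupling over homo-coupling, which is secured by the preference of zerovalent nickel for the sp2 C–I bond, by radical formation from the sp3 C–I bond and by the excess of 11. It also needs oxirane opening at CH2, which is secured because the other oxirane carbon is flanked by a quaternary carbon. Mn is used in place of Zn because zinc would insert directly into the β-alkoxy iodide and expel the ether oxygen, and no basic or polar organometallic reagent meets the lactones.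

## Compound list

1 | prenol (3-methylbut-2-en-1-ol) | CC(C)=CCO | starting material
2 | [(2S)-3,3-dimethyloxiran-2-yl]methanol | OC[C@@H]1OC1(C)C | intermediate
3 | tert-butyl{[(2S)-3,3-dimethyloxiran-2-yl]methoxy}diphenylsilane | CC(C)(C)[Si](OC[C@@H]1OC1(C)C)(c1ccccc1)c1ccccc1 | intermediate
4 | (2R)-1-[(tert-butyldiphenylsilyl)oxy]-3-methylbut-3-en-2-ol | C=C(C)[C@@H](O)CO[Si](c1ccccc1)(c1ccccc1)C(C)(C)C | intermediate
5 | (2S)-1-[(tert-butyldiphenylsilyl)oxy]-3-({(2R)-1-[(tert-butyldiphenylsilyl)oxy]-3-methylbut-3-en-2-yl}oxy)-3-methylbutan-2-ol | C=C(C)[C@H](CO[Si](c1ccccc1)(c1ccccc1)C(C)(C)C)OC(C)(C)[C@@H](O)CO[Si](c1ccccc1)(c1ccccc1)C(C)(C)C | intermediate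
6 | (2S)-3-{[(2R)-1-hydroxy-3-methylbut-3-en-2-yl]oxy}-3-methylbutane-1,2-diol | C=C(C)[C@H](CO)OC(C)(C)[C@@H](O)CO | intermediate
7 | (2R)-1-iodo-3-{[(2R)-1-iodo-3-methylbut-3-en-2-yl]oxy}-3-methylbutan-2-ol | C=C(C)[C@H](CI)OC(C)(C)[C@@H](O)CI | intermediate
8 | (2S)-2-(2-{[(2R)-1-iodo-3-methylbut-3-en-2-yl]oxy}propan-2-yl)oxirane | C=C(C)[C@H](CI)OC(C)(C)[C@@H]1CO1 | intermediate
9 | umbelliferone (7-hydroxy-2H-chromen-2-one) | O=c1ccc2ccc(O)cc2o1 | starting material
10 | 7-hydroxy-8-iodo-2H-chromen-2-one | O=c1ccc2ccc(O)c(I)c2o1 | intermediate
11 | 8-iodo-7-methoxy-2H-chromen-2-one | COc1ccc2ccc(=O)oc2c1I | intermediate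
12 | 7-methoxy-8-[(2S)-3-methyl-2-({2-[(2S)-oxiran-2-yl]propan-2-yl}oxy)but-3-en-1-yl]-2H-chromen-2-one | C=C(C)[C@H](Cc1c(OC)ccc2ccc(=O)oc12)OC(C)(C)[C@@H]1CO1 | intermediate
13 | 8-[(2S)-2-{[(3R)-3-hydroxy-4-iodo-2-methylbutan-2-yl]oxy}-3-methylbut-3-en-1-yl]-7-methoxy-2H-chromen-2-one | C=C(C)[C@H](Cc1c(OC)ccc2ccc(=O)oc12)OC(C)(C)[C@@H](O)CI | intermediate
14 | 8-[(2S)-2-hydroxy-3-{[(2S)-1-(7-methoxy-2-oxo-2H-chromen-8-yl)-3-methylbut-3-en-2-yl]oxy}-3-methylbutyl]-7-methoxy-2H-chromen-2-one | C=C(C)[C@H](Cc1c(OC)ccc2ccc(=O)oc12)OC(C)(C)[C@@H](O)Cc1c(OC)ccc2ccc(=O)oc12 | target

## Step count and least certain steps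

Total: 9 steps. Longest linear sequence: 7 steps (steps 1 to 6 and step 9, from 1 to 14). The coumarin branch (steps 7 and 8) joins at step 9.

**Step 9 (key step).**
- What may go wrong: nickel insertion into the doubly ortho-substituted C8–I bond and capture of the radical at the crowded arylnickel may be slow. Biaryl homo-coupling and simple reduction of the alkyl arms could then win.
- The primary radicals may add to the C3=C4 bond of a coumarin.
- The homoallylic radical of the butenyl arm may undergo a 1,2-vinyl shift through a cyclopropylcarbinyl radical.
- An alkylnickel may lose its β-oxygen, which on the butenyl arm would cleave the ether.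
- The second coupling may stall after the first arm has reacted.
- Fallback, from 7 and 11, returning at 14: the hydroxyl of 7, isolated after step 5, is capped with TMSCl and imidazole to give the trimethylsilyl ether F1. Compound 11 is converted with Zn dust and LiCl in THF into (7-methoxy-2-oxo-2H-chromen-8-yl)zinc iodide F2. A twofold nickel-catalysed Negishi alkylation of F1 with F2 (Ni(acac)2, 4-fluorostyrene, THF–NMP, −10 °C) should give the trimethylsilyl ether of the target F3. Methanolic citric acid removes the silyl group to give 14. Here the arene enters by transmetalation, so nothing depends on nickel inserting into the hindered aryl iodide in competition with the alkyl iodides.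

**Step 3.**
- What may go wrong: capture of the activated oxirane at its tertiary carbon by the hindered secondary alcohol may be slower than hydride shift to the ketone (Meinwald rearrangement), fluoride transfer from boron, proton loss to an allylic alcohol, or oligomerisation.
- Fallback, from 4, returning at 5: two molecules of 4 are joined by alkoxymercuration without any epoxide. Hg(OCOCF3)2 (half a molar amount relative to 4, CH2Cl2, 0 °C) activates the isopropenyl group of one molecule, and the hydroxyl of a second adds at the internal carbon (Markovnikov) to give the β-alkoxyalkylmercury trifluoroacetate F4. The configuration at its mercurated quaternary carbon is irrelevant. Alkaline NaBH4 replaces mercury by hydrogen and gives 5. Conversion is kept partial so that the remaining isopropenyl group of 5 does not react further, and 4 is recycled.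

**Step 5.**
- What may go wrong: a neighbouring hydroxyl may take part at the alkoxyphosphonium stage. The secondary hydroxyl could close a 1,4-dioxane onto the activated carbon of the other arm, the diol arm could be tied up as a cyclic phosphorane and convert incompletely, or the vicinal diol arm could be deoxygenated to an alkene if the reagents are in excess or warm.
- Fallback, from 6, returning at 8: the two primary hydroxyls are tosylated (TsCl, Et3N, cat. Bu2SnO, CH2Cl2) to give the bis-tosylate F5. K2CO3 in MeOH closes the oxirane to give the epoxy tosylate F6. NaI in acetone with NaHCO3 exchanges the remaining tosylate for iodide and gives 8. This path also replaces step 6 and never passes through a free iodohydrin.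

**Step 2.**
- What may go wrong: the amide may remove a proton from C1, next to the silyloxy group, instead of from a methyl group, or may attack or shift the silyl group.
- Fallback, from 2, returning at 4: the epoxy alcohol 2 is isolated from step 1 by non-aqueous work-up and rearranged before protection. Ti(OiPr)4 in CH2Cl2 at room temperature binds the hydroxyl and opens the oxirane at C3 with loss of a methyl proton (the hydroxyl-directed epoxy alcohol to ene-diol rearrangement), giving (2R)-3-methylbut-3-ene-1,2-diol F7. Silylation of the primary hydroxyl (TBDPSCl, imidazole, DMF, 0 °C) gives 4.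

## Further compounds

F1 | step 9 | {[(2R)-1-iodo-3-{[(2R)-1-iodo-3-methylbut-3-en-2-yl]oxy}-3-methylbutan-2-yl]oxy}trimethylsilane | C=C(C)[C@H](CI)OC(C)(C)[C@@H](O[Si](C)(C)C)CI
F2 | step 9 | (7-methoxy-2-oxo-2H-chromen-8-yl)zinc iodide | COc1ccc2ccc(=O)oc2c1[Zn]I
F3 | step 9 | trimethylsilyl ether of 14 | C=C(C)[C@H](Cc1c(OC)ccc2ccc(=O)oc12)OC(C)(C)[C@@H](O[Si](C)(C)C)Cc1c(OC)ccc2ccc(=O)oc12
F4 | step 3 | {(3S)-4-[(tert-butyldiphenylsilyl)oxy]-2-({(2R)-1-[(tert-butyldiphenylsilyl)oxy]-3-methylbut-3-en-2-yl}oxy)-3-hydroxy-2-methylbutyl}mercury trifluoroacetate (either configuration at C2) | C=C(C)[C@H](CO[Si](c1ccccc1)(c1ccccc1)C(C)(C)C)OC(C)(C[Hg]OC(=O)C(F)(F)F)[C@@H](O)CO[Si](c1ccccc1)(c1ccccc1)C(C)(C)C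
F5 | step 5 | (2S)-2-hydroxy-3-methyl-3-({(2R)-3-methyl-1-[(4-methylbenzenesulfonyl)oxy]but-3-en-2-yl}oxy)butyl 4-methylbenzenesulfonate | C=C(C)[C@H](COS(=O)(=O)c1ccc(C)cc1)OC(C)(C)[C@@H](O)COS(=O)(=O)c1ccc(C)cc1
F6 | step 5 | (2R)-3-methyl-2-({2-[(2S)-oxiran-2-yl]propan-2-yl}oxy)but-3-en-1-yl 4-methylbenzenesulfonate | C=C(C)[C@H](COS(=O)(=O)c1ccc(C)cc1)OC(C)(C)[C@@H]1CO1
F7 | step 2 | (2R)-3-methylbut-3-ene-1,2-diol | C=C(C)[C@@H](O)CO
A1 | alternative 1 | (3S,6S)-3,6-bis[(7-methoxy-2-oxo-2H-chromen-8-yl)methyl]-5,5-dimethyl-1,4-dioxan-2-one (cis) | O=C1[C@H](Cc2c(OC)ccc3ccc(=O)oc23)OC(C)(C)[C@H](Cc2c(OC)ccc3ccc(=O)oc23)O1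
A2 | alternative 1 | (2S)-3-hydroxy-1-(7-methoxy-2-oxo-2H-chromen-8-yl)-3-methylbutan-2-yl (2R)-2-hydroxy-3-(7-methoxy-2-oxo-2H-chromen-8-yl)propanoate | CC(C)(O)[C@H](Cc1c(OC)ccc2ccc(=O)oc12)OC(=O)[C@H](O)Cc1c(OC)ccc2ccc(=O)oc12
A3 | alternative 2 | triethylsilyl ether of 14 | C=C(C)[C@H](Cc1c(OC)ccc2ccc(=O)oc12)OC(C)(C)[C@@H](O[Si](CC)(CC)CC)Cc1c(OC)ccc2ccc(=O)oc12
A4 | alternative 2 | bis-salicylaldehyde: 3,3'-substituted bis(2-hydroxy-4-methoxybenzaldehyde) on the triethylsilylated C10 ether chain | C=C(C)[C@H](Cc1c(OC)ccc(C=O)c1O)OC(C)(C)[C@@H](O[Si](CC)(CC)CC)Cc1c(OC)ccc(C=O)c1O
A5 | alternative 2 | (triphenylphosphoranylidene)ketene | O=C=C=P(c1ccccc1)(c1ccccc1)c1ccccc1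
A6 | alternative 3 | silylated bis(2-alkyl-3-methoxyphenol) ether | C=C(C)[C@H](Cc1c(OC)cccc1O)OC(C)(C)[C@@H](O[Si](CC)(CC)CC)Cc1c(OC)cccc1O
A7 | alternative 3 | bis(1-methoxyalkyne) on the triethylsilylated C10 ether chain | C=C(C)[C@H](CC#COC)OC(C)(C)[C@@H](O[Si](CC)(CC)CC)CC#COC
A8 | alternative 3 | cyclobutenone | O=C1C=CC1
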